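0.230 mM min⁻¹ is the number I carry from Monday's run, whose product reached 20% of 0.046 M solid substrate at 40.0 min. I call it the delivery rate: product concentration made per minute, taken as the same whatever the charge.

the same everywhere: enzyme 3.9 µM; added ligand 6.9 µM
- Monday's: solid substrate 0.046 M; run made earlier
- Thursday's: solid substrate 0.10 M; run made earlier
- flask: solid substrate 0.069 M

| run | time / min | product / % |
|---|---|---|
| Monday's | 2.00 | 2 |
| Monday's | 6.00 | 1 |
| Monday's | 12.0 | 7 |
| Monday's | 15.0 | 7 |
| Monday's | 25.0 | 11 |
| Monday's | 30.0 | 11 |
| Monday's | 40.0 | 20 |
| Thursday's | 3.00 | 1 |
| Thursday's | 5.00 | 0 |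
| Thursday's | 8.00 | 3 |
| Thursday's | 12.0 | 1 |
| Thursday's | 15.0 | 2 |
| Thursday's | 25.0 | 0 |
| Thursday's | 40.0 | 7 |

(each reading ± 2 percentage points)

1. apparent order in enzyme when 30% of the solid substrate are converted (what has only dissolved counts as not reacted) (percent change of the rate of making product for one percent more enzyme charged)

Thursday's run tests this. With 0.10 M charged, the delivery rate puts product at 9.20% at 40.0 min; the reading is 7%, with a scatter of 2 percentage points. So more solid gives no more product per minute, which looks like product paced by the dissolving of the solid.

Now the ledger for the flask, where solid substrate is the limiting reagent. Of 0.069 M charged, the entry for 30% conversion is 20.7 mM, which takes 90.0 min at the delivery rate. The whole charge closes the books at 300 min, if the rate holds to the end. If dissolving paces product, more enzyme adds little, so I reckon the order in enzyme near zero. That is a guess, since no run varied enzyme.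

The forecast differs: it gives 1.5, reasoning that “More solid therefore means slower reaction”.

    starting material + enzyme → product + enzyme, rate k1*[starting material]*[enzyme]/(1 + ([starting material]/Km1) + ([product]/Kp1)) (0.0850 M, 35.0 mM, k = 45000 L mol⁻¹ s⁻¹)
    enzyme + added ligand ⇌ idle complex, settled at all times (K = 2.60 × 10⁵ L mol⁻¹)
    solid substrate ⇌ starting material, rate k3*(cs3 - [starting material]) while solid is left; crystals form when [starting material] > cs3 (solubility = 3.80 mM, k = 0.0530 min⁻¹)

The flask gives an order of 0.023, and it makes product at 0.198 mM min⁻¹ at 30% conversion, reached at 105 min against my 90.0 min, so the delivery rate of 0.230 mM min⁻¹ ran a little high. In the flask, solid substrate dissolves while solid is left, and at 40.0 min it stands at 88.5% with starting material at 0.0748%, while enzyme stays at 44.8% beside 55.2% idle complex. The flask's rate at 298 min is still 0.99 of that value, and at 400 min solid substrate is at 0% and product at 100%.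

Readings and results were computed for substances that don't exist.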